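Slowness buys nothing in these runs: in the autumn run, single product goes from 40.5 % at 15.0 h to 42.8 % at 50.0 h, about the scatter's reach.

all flasks: starting material 16 mM
- autumn: partner 1 equiv; capture agent 0.32 mM; run made earlier
- winter: partner 3.9 equiv; capture agent 0.32 mM; run made earlier
- south-west: partner 2.50 equiv; capture agent 0.320 mM; time 4.0 d
- east: partner 0.800 equiv; capture agent 0.320 mM; time 4.0 d

- autumn (time / h: single product / %, bis adduct / %): 6.00: 36.4, 4.8; 15.0: 40.5, 2.7; 30.0: 41.0, 1.8; 50.0: 42.8, 0
- winter (time / h: single product / %, bis adduct / %): 4.00: 31.0, 20.6; 8.00: 16.2, 12.3; 20.0: 0, 0; 50.0: 2.4, 0.1

(scatter of a reading: 1 percentage point)

* which of these holds the largest part of the starting material at the end of south-west (tetra adduct / bis adduct / starting material / triple product / single product)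
* which of these holds the largest part of the starting material at the end of east (tetra adduct / bis adduct / starting material / triple product / single product)
* final single product in east, as a percentage of the starting material charged

Time first. By hand, more time gives more single product while partner lasts, but the autumn plateau shows that stage ending, so I expect nothing from the longer time. Capture agent next. Its charge is 2.00 % of the starting material, so taken one to one it can remove that share; I leave it out. Concentration is the same in both runs, so they tell me nothing about it. Partner last: with 3.9 equiv, the winter run reads 0 % single product at 20.0 h, while the autumn run with 1 equiv reads 40.5 % at 15.0 h.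

Autumn also shows the price. Bis adduct falls from 4.8 % to 0 % while single product stops rising, so I take it that bis adduct leaves without using partner. Each lost single product then costs one extra partner. Let x be the fraction of starting material unmet by partner:

x = 1 − (partner equivalents + single product)/2

single product = (x^s − x)/(1 − s)

Here s is the selectivity factor, the rate at which single product meets partner over that of starting material. Autumn's plateau of 41.4 % gives x = 29.3 %. Trying 0.5 and 0.7 and interpolating gives s = 0.766.

For east, partner is the limiting reagent. I start from the plateau:

round one: x = 39.3 %, single product 41.0 %

round two: x = 39.5 %, single product 41.0 %

So I expect single product to lead east, narrowly. South-west has 0.500 equivalents beyond two per starting material, so I guess triple product leads there.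

The forecast says tetra adduct for south-west, starting material for east and 38 %: “points to tetra adduct as the sink”.

    starting material → decomposition product (k = 8.30 × 10⁻⁷ /s)
    single product + capture agent → trapped intermediate (k = 0.0300 /M/s)
    partner + triple product → tetra adduct (k = 1.40 × 10⁻⁴ /M/s)
    bis adduct → over-reaction product (k = 8.70 × 10⁻⁵ /s)
    partner + bis adduct → triple product (k = 0.00170 /M/s)
    starting material + partner → single product (k = 0.00330 /M/s)
    partner + single product → bis adduct (k = 0.00240 /M/s)

East ends with 39.9 % single product, ahead of the other listed species, and triple product leads the listed species in south-west at 15.9 %. East's 29.0 % starting material stands beside 10.6 % decomposition product. Taking those together as x = 39.6 %, s gives 41.0 %, against 41.9 % of single product plus trapped intermediate.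

With 0.200 equiv of partner, two rounds give x = 80.8 % and 17.6 % single product. That flask ends with 15.4 % single product, 2.00 % trapped intermediate, 60.8 % starting material and 20.5 % decomposition product.

(The runs were computed from invented constants; the scatter is artificial.)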